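**Plan**
1. Retrosynthetic cuts, in order: the three aryl O–CH3 bonds and the two aryl–CHO bonds; C11–O (hydration of an isopropenyl group); C1′–H, C1′–aryl and C1′–CH2 (the side chain is grown on a C1 carbonyl); C7–C11; C4–CH3; last, ring B at C9–C10 and C5=C6, which leads back to 2-methylcyclohexane-1,3-dione and methyl vinyl ketone.
2. Forward: ring B is annulated onto ring A in one pot (step 1); C4 and C7 are then substituted through the enone, the C1 carbonyl is turned into the benzylic side chain, and the phloroglucinol dialdehyde is unveiled last.
3. Enabling feature: the quaternary C10 lies between C1 and C5, so both can be carbonyl carbons of one mirror-symmetric 2-methyl-1,3-dione. C5=C6 next to C7 (taken back to a ketone) is an aldol-condensation retron and C9–C10 a conjugate-addition retron. A proline-catalysed Robinson annulation therefore forms both bonds, fixes C10 and leaves the C1 ketone as the handle for the side chain.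
4. Stereochemistry: C10 from the catalyst; C4 by hydrogenation anti to the axial C10 methyl; C7 by Luche reduction, Mitsunobu inversion and anti allylic substitution; C1 by equilibration next to a carbonyl; C1′ by hydride delivery to a benzylic cation under allylic 1,3-strain control.

Key step: step 1

Numbering used below (eudesmane type): ring A = C1, C2, C3, C4, C5, C10; ring B = C5 to C10; C10 carries the angular methyl, C1 the side chain (benzylic carbon C1′), C4 the secondary methyl, C7 the 2-hydroxypropan-2-yl group (carbinol carbon C11).
Assumption: the C1 carbinol of 7, 8 and 10 is drawn for hydride attack anti to the C10 methyl; this centre is destroyed in step 7 and its configuration has no consequence.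

**Step 1**
Reactants: 1 2-methylcyclohexane-1,3-dione; 2 methyl vinyl ketone
Product: 4 (S)-Wieland–Miescher ketone, via triketone 3 (not isolated)
Conditions: L-proline (cat.), DMSO, rt to 35 °C, one pot; recrystallisation to upgrade enantiopurity if required
Reagents that add atoms: none
Why: This is a Hajos–Parrish–Eder–Sauer–Wiechert-type Robinson annulation: conjugate addition of the dione (C10) to the enone gives the achiral triketone 3 (C9–C10 bond), whose side-chain ketone forms an enamine with L-proline that adds to one of the two enantiotopic ring carbonyls and then dehydrates (C5=C6 bond). Ring B closes in a 6-(enolendo)-exo-trig aldol mode. The only stereocentre, quaternary C10, is set by the catalyst, because the carboxylic acid of the proline enamine hydrogen-bonds to and so selects one ring carbonyl, which with the natural amino acid should give the (S)-ketone, the series that maps onto the target. The selectivity needed is the differentiation of the carbonyl groups C1 and C5, and it is secured by the mirror plane of 3 through C10, so that the catalyst alone decides. The closest known reaction type is the proline-catalysed intramolecular aldol condensation of 2-alkyl-2-(3-oxobutyl)cycloalkane-1,3-diones.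

**Step 2**
Reactants: 4 (S)-Wieland–Miescher ketone
Product: 5 4-methylene dienedione (exocyclic CH2 on C4)
Conditions: CH2(OEt)2, POCl3, NaOAc, CHCl3, reflux
Reagents that add atoms: diethoxymethane CCOCOCC
Why: Direct gamma-methylenation of a cyclic enone through its extended dienol, as used on steroidal 3-oxo-4-enes: C4 is the only gamma position with hydrogens, it attacks the ethoxymethyl cation and ethanol is lost, while the hindered C1 ketone enolises more slowly and should be left alone.

**Step 3**
Reactants: 5 4-methylene dienedione
Product: 6 4-methyl enedione (C4 methyl cis to the C10 methyl)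
Conditions: H2 (1 atm), RhCl(PPh3)3 (cat.), benzene, rt; used at once
Reagents that add atoms: none
Why: Homogeneous catalytic hydrogenation picks the exocyclic 1,1-disubstituted alkene over the trisubstituted enone and should deliver hydrogen to the face opposite the axial C10 methyl, which places the new methyl cis to it (the kinetic, less stable epimer, as in the hydrogenation of 6-methylene steroids), so acid and base are excluded until the C7 ketone is gone.

**Step 4**
Reactants: 6 4-methyl enedione
Product: 7 diol (C7 allylic alcohol and C1 alcohol, both hydroxyls cis to the C10 methyl)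
Conditions: NaBH4, CeCl3·7H2O, MeOH, −40 to 0 °C
Reagents that add atoms: none
Why: Luche reduction gives 1,2-addition to the enone with the pseudo-equatorial C7 alcohol cis to the C10 methyl (as for 3-oxo-4-ene steroids) and also reduces the C1 ketone, whose configuration is of no account; removal of the C7 carbonyl ends the risk of epimerisation at C4.

**Step 5**
Reactants: 7 diol
Product: 8 C7 benzoate (benzoyloxy trans to the C10 methyl, C1 hydroxyl free)
Conditions: PhCO2H, PPh3, DIAD, toluene, 0 °C to rt
Reagents that add atoms: benzoic acid OC(=O)c1ccccc1
Why: Mitsunobu esterification inverts the unhindered allylic C7 carbinol, while the neopentyl C1 hydroxyl next to quaternary C10 should not react.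

**Step 6**
Reactants: 8 C7 benzoate; 9 isopropenylmagnesium bromide
Product: 10 C7-isopropenyl alcohol (isopropenyl cis to the C10 methyl)
Conditions: 9 (excess, added quickly), Li2CuCl4 (cat.), THF, −30 °C
Reagents that add atoms: none
Why: Copper-catalysed allylic substitution with a Grignard reagent proceeds anti to the leaving group and should occur at C7, because the other allyl terminus C5 is fully substituted and flanked by quaternary C10; inversion of the trans benzoate sets the C7 side chain cis to the C10 methyl.

**Step 7**
Reactants: 10 C7-isopropenyl alcohol
Product: 11 C1 ketone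
Conditions: Dess–Martin periodinane, NaHCO3, CH2Cl2, rt
Reagents that add atoms: none
Why: Buffered periodinane oxidation of a hindered secondary alcohol leaves both alkenes and the C4 and C7 centres untouched.

**Step 8**
Reactants: 11 C1 ketone
Product: 12 C1 nitrile (cyano group cis to the C10 methyl)
Conditions: TosMIC, t-BuOK, DME, EtOH (2 equiv), 0 to 40 °C
Reagents that add atoms: tosylmethyl isocyanide Cc1ccc(cc1)S(=O)(=O)C[N+]#[C-]
Why: The van Leusen reductive cyanation works on ketones flanked by a quaternary carbon (17-oxo steroids); the basic medium should equilibrate C1 to the equatorial nitrile, and both epimers converge at 15 in any case.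

**Step 9**
Reactants: 12 C1 nitrile; 13 isobutylmagnesium bromide
Product: 15 C1 3-methylbutanoyl ketone, via magnesium ketimine 14 (not isolated)
Conditions: 13, toluene/THF, 60 °C; then 1 M aq. HCl, 0 °C to rt; K2CO3, MeOH, rt to equilibrate C1
Reagents that add atoms: water O
Why: Grignard addition to a nitrile stops at the imine salt, which is hydrolysed to the ketone; C1, now alpha to a carbonyl, settles in the equatorial configuration cis to the C10 methyl.

**Step 10**
Reactants: 15 C1 3-methylbutanoyl ketone; 16 1,3,5-trimethoxybenzene
Product: 17 tertiary benzylic alcohol (C1′ carbinol, either epimer)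
Conditions: 16, n-BuLi, THF, 0 °C; CeCl3, −78 °C; then 15, −78 to 0 °C
Reagents that add atoms: none
Why: Lithiation between two methoxy groups and transmetalation to the organocerium reagent gives 1,2-addition to the hindered, enolisable ketone; the configuration of the new carbinol does not matter because it is ionised in the next step.

**Step 11**
Reactants: 17 tertiary benzylic alcohol
Product: 18 (1′S)-trimethoxyphenyl compound
Conditions: Et3SiH (excess), CF3CO2H (2 equiv), CH2Cl2, −78 to −40 °C
Reagents that add atoms: none
Why: Ionic hydrogenation: the 2,4,6-trimethoxybenzylic cation forms far more readily than either alkene is protonated; allylic 1,3-strain against an ortho methoxy group should hold the C1–H bond in the plane of the cation, so the silane adds anti to quaternary C10 and gives the (S) centre at C1′.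

**Step 12**
Reactants: 18 (1′S)-trimethoxyphenyl compound
Product: 19 C11 tertiary alcohol
Conditions: Co(acac)2 (cat.), PhSiH3, O2 (1 atm), THF/i-PrOH, rt
Reagents that add atoms: dioxygen O=O
Why: Mukaiyama hydration is Markovnikov, and hydrogen-atom transfer should be faster to the 1,1-disubstituted isopropenyl group than to the hindered trisubstituted C5=C6 alkene; no stereocentre is formed.

**Step 13**
Reactants: 19 C11 tertiary alcohol
Product: 21 dialdehyde trimethyl ether, via lithium hemiaminal 20 (not isolated)
Conditions: n-BuLi (2.2 equiv), TMEDA, THF, 0 °C; DMF (1 equiv), −78 to 0 °C; n-BuLi (1.2 equiv), 0 °C; DMF; then H2O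
Reagents that add atoms: N,N-dimethylformamide CN(C)C=O
Why: Directed ortho-lithiation and formylation is run twice in one pot: each remaining ring C–H lies between two methoxy groups, the first formyl group stays masked as its lithium amino alkoxide 20 during the second lithiation, and the tertiary alcohol is carried as its alkoxide.

**Step 14**
Reactants: 21 dialdehyde trimethyl ether
Product: 22 target CNP0108656.4
Conditions: LiSC6H4Me-4 (excess), HMPA/toluene, 110 °C; then aq. NH4Cl
Reagents that add atoms: none
Why: Thiolate SN2 O-demethylation cleaves the three aryl methyl ethers, each ortho to a formyl group, under basic conditions; this avoids the Lewis or protic acids that would close the tertiary alcohol onto the C5=C6 alkene.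

**Compound list**
1 | 2-methylcyclohexane-1,3-dione | CC1C(=O)CCCC1=O | starting material
2 | methyl vinyl ketone (but-3-en-2-one) | CC(=O)C=C | starting material
3 | 2-methyl-2-(3-oxobutyl)cyclohexane-1,3-dione | CC(=O)CCC1(C)C(=O)CCCC1=O | intermediate
4 | (S)-Wieland–Miescher ketone, (8aS)-8a-methyl-3,4,8,8a-tetrahydronaphthalene-1,6(2H,7H)-dione (C1 ketone, C5=C6–C7=O enone) | O=C1CCCC2=CC(=O)CC[C@@]21C | intermediate
5 | 4 with an exocyclic methylene on C4 | O=C1CCC(=C)C2=CC(=O)CC[C@@]21C | intermediate
6 | 4 with a C4 methyl cis to the C10 methyl | O=C1CC[C@@H](C)C2=CC(=O)CC[C@@]21C | intermediate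
7 | C1,C7-diol of 6, both hydroxyls cis to the C10 methyl, C5=C6 alkene | O[C@H]1CC[C@@H](C)C2=C[C@@H](O)CC[C@@]21C | intermediate
8 | C7 benzoate of the C7-epimeric diol (benzoyloxy trans to the C10 methyl), C1 hydroxyl free | O[C@H]1CC[C@@H](C)C2=C[C@H](OC(=O)c3ccccc3)CC[C@@]21C | intermediate
9 | isopropenylmagnesium bromide | CC(=C)[Mg]Br | starting material
10 | C1 alcohol with C7 isopropenyl cis to the C10 methyl | O[C@H]1CC[C@@H](C)C2=C[C@@H](C(C)=C)CC[C@@]21C | intermediate
11 | C1 ketone with C7 isopropenyl | O=C1CC[C@@H](C)C2=C[C@@H](C(C)=C)CC[C@@]21C | intermediate
12 | C1 nitrile, cyano cis to the C10 methyl | N#C[C@H]1CC[C@@H](C)C2=C[C@@H](C(C)=C)CC[C@@]21C | intermediate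
13 | isobutylmagnesium bromide | CC(C)C[Mg]Br | starting material
14 | N-bromomagnesio ketimine from 12 and 13 | CC(C)CC(=N[Mg]Br)[C@H]1CC[C@@H](C)C2=C[C@@H](C(C)=C)CC[C@@]21C | intermediate
15 | C1 3-methylbutanoyl ketone, acyl group cis to the C10 methyl | CC(C)CC(=O)[C@H]1CC[C@@H](C)C2=C[C@@H](C(C)=C)CC[C@@]21C | intermediate
16 | 1,3,5-trimethoxybenzene | COc1cc(OC)cc(OC)c1 | starting material
17 | tertiary alcohol at C1′ bearing isobutyl, 2,4,6-trimethoxyphenyl and the C1 ring carbon (C1′ epimers) | CC(C)CC(O)(c1c(OC)cc(OC)cc1OC)[C@H]1CC[C@@H](C)C2=C[C@@H](C(C)=C)CC[C@@]21C | intermediate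
18 | (1′S)-1′-(2,4,6-trimethoxyphenyl) compound with C7 isopropenyl | CC(C)C[C@H](c1c(OC)cc(OC)cc1OC)[C@H]1CC[C@@H](C)C2=C[C@@H](C(C)=C)CC[C@@]21C | intermediate
19 | 18 with the isopropenyl group hydrated to the C11 tertiary alcohol | CC(C)C[C@H](c1c(OC)cc(OC)cc1OC)[C@H]1CC[C@@H](C)C2=C[C@@H](C(C)(C)O)CC[C@@]21C | intermediate
20 | mono-formyl adduct of 19 as lithium (dimethylamino)alkoxide, C11 lithium alkoxide | CC(C)C[C@H](c1c(OC)cc(OC)c(C(O[Li])N(C)C)c1OC)[C@H]1CC[C@@H](C)C2=C[C@@H](C(C)(C)O[Li])CC[C@@]21C | intermediate
21 | 3,5-diformyl-2,4,6-trimethoxyphenyl compound (trimethyl ether of the target) | CC(C)C[C@H](c1c(OC)c(C=O)c(OC)c(C=O)c1OC)[C@H]1CC[C@@H](C)C2=C[C@@H](C(C)(C)O)CC[C@@]21C | intermediate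
22 | CNP0108656.4, 2,4,6-trihydroxy-5-[(1′S)-3-methyl-1-(decalinyl)butyl]benzene-1,3-dicarbaldehyde with ring centres 1R,4R,7S,10R in the numbering above | CC(C)C[C@H](c1c(O)c(C=O)c(O)c(C=O)c1O)[C@H]1CC[C@@H](C)C2=C[C@@H](C(C)(C)O)CC[C@@]21C | target

**Totals**
Total step count: 14. Longest linear sequence: 14 steps (from 1 and 2; 9, 13 and 16 are bought).

**Steps most likely to fail**

Step 11. What may go wrong: poor facial selectivity in the hydride transfer if the hindered aryl group twists out of the cation plane; protonation of the isopropenyl or ring alkene by the acid; and loss of the C1 configuration through elimination and reprotonation of the cation. The fallback sets C1′ in a C–C bond-forming step instead, sets out from 12 and comes back at 18 (it also bypasses steps 9 and 10). Nitrile 12 is reduced with i-Bu2AlH (toluene, −78 °C, then aqueous work-up) to the C1 aldehyde F1. Henry addition of 2-methyl-1-nitropropane (DBU, THF) gives the nitro alcohol F2, which is dehydrated (MsCl, Et3N) to the (E)-nitroalkene F3, in which the isopropyl group is cis to C1. Friedel–Crafts conjugate addition of 16 (hexafluoropropan-2-ol, or Zn(OTf)2 in CH2Cl2) gives the nitro adduct F4; the cis isopropyl group enforces allylic 1,3-strain that keeps C1–H in the alkene plane, so the arene should add anti to C10 and give the same C1′ configuration. Radical denitration (Bu3SnH, AIBN, toluene, 110 °C) then gives 18.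

Step 6. What may go wrong: attack at the wrong allyl terminus or no reaction at the hindered allylic ester, erosion of the anti stereochemistry through allyl isomerisation, and elimination to a diene. The fallback leaves organocopper chemistry for a π-allylpalladium cross-coupling, sets out from 8 and comes back at 10. Benzoate 8 is treated with isopropenylboronic acid pinacol ester, Pd(PPh3)4 (cat.) and K3PO4 in THF/H2O at 50 °C. Ionisation anti to the benzoate, transmetalation and reductive elimination on the metal face give net inversion at the less hindered terminus C7. No new compound is made.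

Step 3. What may go wrong: poor facial selectivity in the hydrogenation, migration of the exocyclic alkene into the ring, and epimerisation of the strained C4 methyl (1,3-diaxial to the C10 methyl) through the dienol before the ketone is reduced.

**Further compounds**
F1 | step 11 | C1 aldehyde (formyl cis to the C10 methyl, C7 isopropenyl) | O=C[C@H]1CC[C@@H](C)C2=C[C@@H](C(C)=C)CC[C@@]21C
F2 | step 11 | nitro alcohol from F1 and 2-methyl-1-nitropropane (carbinol and nitro centres as formed) | CC(C)C([N+](=O)[O-])C(O)[C@H]1CC[C@@H](C)C2=C[C@@H](C(C)=C)CC[C@@]21C
F3 | step 11 | (E)-nitroalkene, isopropyl cis to C1 | CC(C)/C([N+](=O)[O-])=C\[C@H]1CC[C@@H](C)C2=C[C@@H](C(C)=C)CC[C@@]21C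
F4 | step 11 | nitro adduct with 2,4,6-trimethoxyphenyl on C1′ (C1′ as in 18, nitro centre as formed) | CC(C)C([N+](=O)[O-])[C@H](c1c(OC)cc(OC)cc1OC)[C@H]1CC[C@@H](C)C2=C[C@@H](C(C)=C)CC[C@@]21C
F0 | step 6 | none | none
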